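(Readings and results come from a simulation with made-up constants, noise included.)

I began from two constants, an intercept a and a slope b, in a loss constant k = a + b[coupling partner]. Here k is the natural logarithm of charged over remaining starting material, divided by the time (an apparent first-order rate constant).

| flask | starting material | coupling partner | remark | time |
|---|---|---|---|---|
| teal | 0.087 M | 0.030 M | run made earlier |  |
| ochre | 0.087 M | 0.046 M | run made earlier |  |
| flask | 0.087 M | 0.0609 M |  | 25 h |

| run | time / h | starting material / % | target / % | over-reaction product / % |
|---|---|---|---|---|
| teal | 6.00 | 91.8 | 1.1 | 1.4 |
| teal | 12.0 | 87.7 | 2.6 | 0 |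
| teal | 20.0 | 81.6 | 3.7 | 2.4 |
| teal | 25.0 | 78.0 | 4.9 | 4.1 |
| ochre | 3.00 | 94.4 | 1.7 | 0 |
| ochre | 8.00 | 90.2 | 3.9 | 1.2 |
| ochre | 15.0 | 83.0 | 5.6 | 3.3 |
| ochre | 25.0 | 73.9 | 6.4 | 4.3 |

(readings scatter by 1 percentage point)

- a reading or a percentage of starting material is of its free form alone

* where most of what was charged as starting material, at 25 h is found (starting material / target / over-reaction product)
* the largest share itself, whichever of these holds it, in percent of the starting material charged

I followed the ochre run from its first reading to its last. At 3.00 h starting material stood at 94.4 % and target was already forming, at 1.7 %. At 15.0 h target read 5.6 %, over-reaction product 3.3 %, and 8.10 % of the charge appeared in no reading. By 25.0 h target had gained 0.8 percentage points while starting material lost 9.1 points, and the unseen part had reached 15.4 %.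

The last readings gave k = 0.00994 /h in teal and 0.0121 /h in ochre, so I read b = 0.135 /M/h and a = 0.00589 /h. For the flask I reckoned the loss constant k = 0.0141 /h, and from it an estimate of 70.3 % of the starting material remaining at 25 h. That is more than the 29.7 % open to everything else together, so I needed no reckoning of target or over-reaction product to name the largest share.

The forecast named starting material at 70.5 %, slightly above my figure, and its line included “a loss route that doesn't depend on the partner”.

The flask gave starting material at 70.1 %.

    starting material ⇌ dormant form (K = 1.70, k = 0.00710 /h)
    coupling partner + target → over-reaction product (k = 1.34 /M/h)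
    starting material + coupling partner → target + released group (k = 0.150 /M/h)

That share corresponds to k = 0.0142 /h, beside my 0.0141 /h. I then took the neighbour flask, which had 0.024 M of coupling partner, less than teal had, with its starting material charge and its time as in the flask. Moving along the same slope from the flask gave k = 0.00913 /h for the neighbour flask, and from it an estimate of 79.6 % of its starting material remaining. The neighbour flask held 78.4 %.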